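**Retrosynthetic overview**
- Target = 2,4-bis(4-hydroxybenzyl)-5-methoxy-3-(2-phenylethyl)phenol; the last step is global O-debenzylation.
- Benzyl arm next to OMe: aryllithium (from a ring bromide placed para to an oxygen) plus 4-(benzyloxy)benzaldehyde, then ionic deoxygenation.
- Benzyl arm next to OH, and the arene itself: α′-aldol of 3-methoxy-5-(2-phenylethyl)cyclohex-2-enone with 4-(benzyloxy)benzaldehyde, dehydration and isoaromatisation (C=O becomes OH, enol ether becomes OMe).
- Cyclohexane-1,3-dione: intermolecular Michael addition of dimethyl malonate to (E)-6-phenylhex-3-en-2-one, Claisen ring closure, decarboxylation; the enone comes from 3-phenylpropanal by Wittig olefination.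
- Ring order: the central carbocycle is the only ring built (step 2) and is aromatised in step 6; the three outer benzene rings are bought.

Assumption: the target has no stereocentre (it is achiral), so there is no enantiomer to control; chiral intermediates are used as racemates or diastereomer mixtures and all their stereocentres are erased in steps 6 and 10.

**Route**

Step 1
Reactants: 1 3-phenylpropanal; 2 1-(triphenylphosphoranylidene)propan-2-one
Product: 3 (E)-6-phenylhex-3-en-2-one
Conditions: CH2Cl2, reflux, 16 h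
Reagents that add atoms: none
Why: Wittig olefination with a ketone-stabilised ylide gives the (E)-enone cleanly from an unhindered aliphatic aldehyde and avoids aldehyde self-condensation.

Step 2
Reactants: 3 (E)-6-phenylhex-3-en-2-one; 4 dimethyl malonate
Product: 6 methyl 2,4-dioxo-6-(2-phenylethyl)cyclohexane-1-carboxylate (racemic, enolised), via Michael adduct 5 (not isolated)
Conditions: NaOMe (1.1 equiv), MeOH, reflux, 4 h; then 1 M HCl, 0 °C
Reagents that add atoms: none
Why: Intermolecular Michael addition of the malonate anion to the enone joins the two fragments, and the methyl ketone enolate of the adduct then closes the ring by an intramolecular Claisen (Dieckmann-type) condensation driven by formation of the stabilised β-dicarbonyl enolate; the stereocentres are racemic and are removed later.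

Step 3
Reactants: 6 methyl 2,4-dioxo-6-(2-phenylethyl)cyclohexane-1-carboxylate
Product: 8 5-(2-phenylethyl)cyclohexane-1,3-dione, via keto acid 7 (not isolated)
Conditions: 2 M NaOH aq., reflux, 2 h; then conc. HCl to pH 1, 90 °C, 1 h
Reagents that add atoms: none
Why: Saponification followed by decarboxylation of the β-keto acid on acidification gives the symmetric 1,3-dione, which has no stereocentre.

Step 4
Reactants: 8 5-(2-phenylethyl)cyclohexane-1,3-dione
Product: 9 3-methoxy-5-(2-phenylethyl)cyclohex-2-en-1-one (racemic)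
Conditions: MeOH, p-TsOH·H2O (5 mol %), reflux, 3 Å MS
Reagents that add atoms: methanol, CO
Why: Acid-catalysed enol etherification of the symmetric dione gives a single vinylogous ester, which fixes the future OMe oxygen and leaves C6 as the kinetic enolisation site.

Step 5
Reactants: 9 3-methoxy-5-(2-phenylethyl)cyclohex-2-en-1-one; 10 4-(benzyloxy)benzaldehyde
Product: 11 6-{[4-(benzyloxy)phenyl](hydroxy)methyl}-3-methoxy-5-(2-phenylethyl)cyclohex-2-en-1-one (diastereomer mixture, racemic)
Conditions: LDA (1.1 equiv), THF, −78 °C, 45 min; then 10, −78 °C, 1 h; AcOH quench at −78 °C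
Reagents that add atoms: none
Why: Kinetic α′-deprotonation of the vinylogous ester (Stork–Danheiser enolate) and intermolecular aldol addition to the non-enolisable aldehyde form the C–C bond of the first benzyl arm exactly between the carbonyl carbon and the phenethyl-bearing carbon; the three stereocentres need no control because step 6 destroys them.

Step 6
Reactants: 11 6-{[4-(benzyloxy)phenyl](hydroxy)methyl}-3-methoxy-5-(2-phenylethyl)cyclohex-2-en-1-one
Product: 14 2-[4-(benzyloxy)benzyl]-5-methoxy-3-(2-phenylethyl)phenol, via mesylate 12 (not isolated), via arylidene dienone 13 (not isolated)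
Conditions: MsCl (1.3 equiv), Et3N (2 equiv), CH2Cl2, 0 °C; then t-BuOK (2.5 equiv), THF, 0 °C to rt; 1 M HCl work-up
Reagents that add atoms: none
Why: Mesylation and E1cB elimination give the cross-conjugated 6-arylidene dienone, which base isomerises by proton shifts (isoaromatisation) to the phenoxide with the gain of aromaticity as driving force, so the ketone oxygen becomes the free OH and the enol ether the OMe.

Step 7
Reactants: 14 2-[4-(benzyloxy)benzyl]-5-methoxy-3-(2-phenylethyl)phenol
Product: 15 1-(benzyloxy)-2-[4-(benzyloxy)benzyl]-5-methoxy-3-(2-phenylethyl)benzene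
Conditions: BnBr (1.2 equiv), K2CO3 (2 equiv), DMF, rt
Reagents that add atoms: benzyl bromide, BrCc1ccccc1
Why: Williamson etherification protects the phenol for the organolithium step with a group that is removed together with the other benzyl ethers at the end.

Step 8
Reactants: 15 1-(benzyloxy)-2-[4-(benzyloxy)benzyl]-5-methoxy-3-(2-phenylethyl)benzene
Product: 16 1-(benzyloxy)-2-[4-(benzyloxy)benzyl]-4-bromo-5-methoxy-3-(2-phenylethyl)benzene
Conditions: NBS (1.0 equiv), MeCN, −10 to 0 °C, dark
Reagents that add atoms: N-bromosuccinimide, O=C1CCC(=O)N1Br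
Why: Electrophilic aromatic bromination goes to the only free position that is para to an alkoxy group (para to OBn, ortho to OMe) in preference to the position between the two oxygens, as in the 2,6-dibromination of 3,5-dimethoxytoluene.

Step 9
Reactants: 16 1-(benzyloxy)-2-[4-(benzyloxy)benzyl]-4-bromo-5-methoxy-3-(2-phenylethyl)benzene; 10 4-(benzyloxy)benzaldehyde
Product: 18 [4-(benzyloxy)phenyl]{4-(benzyloxy)-3-[4-(benzyloxy)benzyl]-6-methoxy-2-(2-phenylethyl)phenyl}methanol (racemic), via aryllithium 17 (not isolated)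
Conditions: n-BuLi (1.05 equiv), THF, −78 °C, 20 min; then 10 (1.2 equiv), −78 to −20 °C; H2O
Reagents that add atoms: none
Why: Bromine–lithium exchange is faster than any deprotonation at −78 °C and the OMe-stabilised aryllithium adds 1,2 to the non-enolisable aldehyde; the new carbinol stereocentre is racemic and is removed in step 10.

Step 10
Reactants: 18 [4-(benzyloxy)phenyl]{4-(benzyloxy)-3-[4-(benzyloxy)benzyl]-6-methoxy-2-(2-phenylethyl)phenyl}methanol
Product: 19 1-(benzyloxy)-2,4-bis[4-(benzyloxy)benzyl]-5-methoxy-3-(2-phenylethyl)benzene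
Conditions: Et3SiH (3 equiv), TFA (5 equiv), CH2Cl2, −10 to 0 °C
Reagents that add atoms: none
Why: Ionic hydrogenation: the doubly benzylic, alkoxy-stabilised cation forms readily in TFA and is trapped by silane hydride, while benzyl and methyl aryl ethers survive.

Step 11
Reactants: 19 1-(benzyloxy)-2,4-bis[4-(benzyloxy)benzyl]-5-methoxy-3-(2-phenylethyl)benzene
Product: 20 2,4-bis(4-hydroxybenzyl)-5-methoxy-3-(2-phenylethyl)phenol (IN1158)
Conditions: H2 (1 atm), 10 % Pd/C, EtOAc/MeOH 1:1, rt
Reagents that add atoms: none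
Why: Catalytic hydrogenolysis cleaves the three O-benzyl ethers and leaves the methyl ether, the diarylmethane C–C bonds and the bibenzyl untouched.

**Compound list**
1 | 3-phenylpropanal | O=CCCc1ccccc1 | starting material
2 | 1-(triphenylphosphoranylidene)propan-2-one | CC(=O)C=P(c1ccccc1)(c1ccccc1)c1ccccc1 | starting material
3 | (E)-6-phenylhex-3-en-2-one | CC(=O)/C=C/CCc1ccccc1 | intermediate
4 | dimethyl malonate | COC(=O)CC(=O)OC | starting material
5 | dimethyl 2-(5-oxo-1-phenylhexan-3-yl)propanedioate (racemic Michael adduct, not isolated) | COC(=O)C(C(=O)OC)C(CCc1ccccc1)CC(C)=O | intermediate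
6 | methyl 2,4-dioxo-6-(2-phenylethyl)cyclohexane-1-carboxylate (racemic) | COC(=O)C1C(=O)CC(=O)CC1CCc1ccccc1 | intermediate
7 | 2,4-dioxo-6-(2-phenylethyl)cyclohexane-1-carboxylic acid (racemic, not isolated) | OC(=O)C1C(=O)CC(=O)CC1CCc1ccccc1 | intermediate
8 | 5-(2-phenylethyl)cyclohexane-1,3-dione | O=C1CC(=O)CC(CCc2ccccc2)C1 | intermediate
9 | 3-methoxy-5-(2-phenylethyl)cyclohex-2-en-1-one (racemic) | COC1=CC(=O)CC(CCc2ccccc2)C1 | intermediate
10 | 4-(benzyloxy)benzaldehyde | O=Cc1ccc(OCc2ccccc2)cc1 | starting material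
11 | 6-{[4-(benzyloxy)phenyl](hydroxy)methyl}-3-methoxy-5-(2-phenylethyl)cyclohex-2-en-1-one (diastereomer mixture) | COC1=CC(=O)C(C(O)c2ccc(OCc3ccccc3)cc2)C(CCc2ccccc2)C1 | intermediate
12 | [4-(benzyloxy)phenyl][4-methoxy-2-oxo-6-(2-phenylethyl)cyclohex-3-en-1-yl]methyl methanesulfonate (not isolated) | COC1=CC(=O)C(C(OS(C)(=O)=O)c2ccc(OCc3ccccc3)cc2)C(CCc2ccccc2)C1 | intermediate
13 | (6E)-6-[4-(benzyloxy)benzylidene]-3-methoxy-5-(2-phenylethyl)cyclohex-2-en-1-one (racemic, not isolated) | COC1=CC(=O)/C(=C/c2ccc(OCc3ccccc3)cc2)C(CCc2ccccc2)C1 | intermediate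
14 | 2-[4-(benzyloxy)benzyl]-5-methoxy-3-(2-phenylethyl)phenol | COc1cc(O)c(Cc2ccc(OCc3ccccc3)cc2)c(CCc2ccccc2)c1 | intermediate
15 | 1-(benzyloxy)-2-[4-(benzyloxy)benzyl]-5-methoxy-3-(2-phenylethyl)benzene | COc1cc(OCc2ccccc2)c(Cc2ccc(OCc3ccccc3)cc2)c(CCc2ccccc2)c1 | intermediate
16 | 1-(benzyloxy)-2-[4-(benzyloxy)benzyl]-4-bromo-5-methoxy-3-(2-phenylethyl)benzene | COc1cc(OCc2ccccc2)c(Cc2ccc(OCc3ccccc3)cc2)c(CCc2ccccc2)c1Br | intermediate
17 | {4-(benzyloxy)-3-[4-(benzyloxy)benzyl]-6-methoxy-2-(2-phenylethyl)phenyl}lithium (not isolated) | COc1cc(OCc2ccccc2)c(Cc2ccc(OCc3ccccc3)cc2)c(CCc2ccccc2)c1[Li] | intermediate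
18 | [4-(benzyloxy)phenyl]{4-(benzyloxy)-3-[4-(benzyloxy)benzyl]-6-methoxy-2-(2-phenylethyl)phenyl}methanol (racemic) | COc1cc(OCc2ccccc2)c(Cc2ccc(OCc3ccccc3)cc2)c(CCc2ccccc2)c1C(O)c1ccc(OCc2ccccc2)cc1 | intermediate
19 | 1-(benzyloxy)-2,4-bis[4-(benzyloxy)benzyl]-5-methoxy-3-(2-phenylethyl)benzene | COc1cc(OCc2ccccc2)c(Cc2ccc(OCc3ccccc3)cc2)c(CCc2ccccc2)c1Cc1ccc(OCc2ccccc2)cc1 | intermediate
20 | 2,4-bis(4-hydroxybenzyl)-5-methoxy-3-(2-phenylethyl)phenol (IN1158) | COc1cc(O)c(Cc2ccc(O)cc2)c(CCc2ccccc2)c1Cc1ccc(O)cc1 | target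

**Step count:** 11 steps in total. Longest linear sequence: 11 steps (1 to 20); all other inputs are bought.

**Steps most likely to fail and their fallbacks**

Step 6 (dehydration and isoaromatisation; risk of retro-aldol, oligomerisation of dienone 13 or incomplete isomerisation). The fallback sets out from 9 and comes back at 19, aromatising before any benzyl arm is attached. Compound 9 is deprotonated with LDA and treated with PhSeBr (THF, −78 °C) to give 3-methoxy-5-(2-phenylethyl)-6-(phenylselanyl)cyclohex-2-en-1-one F1. Oxidation with H2O2/pyridine (CH2Cl2, 0 °C) causes selenoxide syn-elimination into the ring (the C5 hydrogen is the only β-hydrogen) and the dienone tautomerises to 3-methoxy-5-(2-phenylethyl)phenol F2. Benzylation (BnBr, K2CO3, DMF) gives 1-(benzyloxy)-3-methoxy-5-(2-phenylethyl)benzene F3. NBS (2.05 equiv, MeCN, 0 °C) brominates both positions para to an oxygen and gives 1-(benzyloxy)-2,4-dibromo-5-methoxy-3-(2-phenylethyl)benzene F4. A twofold Negishi coupling with [4-(benzyloxy)benzyl]zinc chloride F5 (made from 4-(benzyloxy)benzyl chloride, zinc dust and LiCl in THF) under Pd(OAc)2/SPhos in THF at 60 °C gives 19, and step 11 follows.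

Step 8 (regioselective monobromination; risk of attack between the two oxygens or over-bromination). The fallback sets out from 14 and comes back at 16, halogenating at the phenol stage so that the free OH, the strongest para director, decides the site. Compound 14 is treated with tetrabutylammonium tribromide (CH2Cl2/MeOH, 0 °C) to give 2-[4-(benzyloxy)benzyl]-4-bromo-5-methoxy-3-(2-phenylethyl)phenol F6, which is O-benzylated (BnBr, K2CO3, DMF) to 16.

Step 9 (hindered aryllithium; risk of proton transfer from benzylic positions or sluggish addition). The fallback sets out from 15 and comes back at 18 with the polarity reversed, so no halide and no aryllithium on the crowded ring is needed. Vilsmeier–Haack formylation of 15 (POCl3, DMF, 0 to 60 °C; aqueous NaOAc) gives 4-(benzyloxy)-3-[4-(benzyloxy)benzyl]-6-methoxy-2-(2-phenylethyl)benzaldehyde F7, formylated para to OBn. Addition of [4-(benzyloxy)phenyl]magnesium bromide F8 (made from 1-(benzyloxy)-4-bromobenzene and Mg in THF) at 0 °C gives 18.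

**Further compounds**
F1 | step 6 | 3-methoxy-5-(2-phenylethyl)-6-(phenylselanyl)cyclohex-2-en-1-one | COC1=CC(=O)C([Se]c2ccccc2)C(CCc2ccccc2)C1
F2 | step 6 | 3-methoxy-5-(2-phenylethyl)phenol | COc1cc(O)cc(CCc2ccccc2)c1
F3 | step 6 | 1-(benzyloxy)-3-methoxy-5-(2-phenylethyl)benzene | COc1cc(OCc2ccccc2)cc(CCc2ccccc2)c1
F4 | step 6 | 1-(benzyloxy)-2,4-dibromo-5-methoxy-3-(2-phenylethyl)benzene | COc1cc(OCc2ccccc2)c(Br)c(CCc2ccccc2)c1Br
F5 | step 6 | [4-(benzyloxy)benzyl]zinc chloride | Cl[Zn]Cc1ccc(OCc2ccccc2)cc1
F6 | step 8 | 2-[4-(benzyloxy)benzyl]-4-bromo-5-methoxy-3-(2-phenylethyl)phenol | COc1cc(O)c(Cc2ccc(OCc3ccccc3)cc2)c(CCc2ccccc2)c1Br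
F7 | step 9 | 4-(benzyloxy)-3-[4-(benzyloxy)benzyl]-6-methoxy-2-(2-phenylethyl)benzaldehyde | COc1cc(OCc2ccccc2)c(Cc2ccc(OCc3ccccc3)cc2)c(CCc2ccccc2)c1C=O
F8 | step 9 | [4-(benzyloxy)phenyl]magnesium bromide | Br[Mg]c1ccc(OCc2ccccc2)cc1
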